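The data are calculated from invented constants; noise was put on by code.

Start with a straight line: replace each run's curve by its mean slope, the product at a late reading divided by the time it took.

| flask | substrate | gas | temperature | remark | time |
|---|---|---|---|---|---|
| larch | 28 mM | 1.3 mM (held) | 80 °C | run made earlier |  |
| maple | 44 mM | 1.3 mM (held) | 102 °C | run made earlier |  |
| south-west | 20 mM | 1.3 mM (held) | 90 °C |  | 3.0 h |
| west | 20 mM | 1.3 mM (held) | 70 °C |  | 3.0 h |
| north | 20 mM | 1.3 mM (held) | 110 °C |  | 3.0 h |

larch run (percent of the substrate charged)

| time / h | product / % |
|---|---|
| 0.333 | 0 |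
| 0.500 | 0 |
| 1.00 | 6 |
| 2.00 | 14 |
| 4.00 | 26 |

maple run (percent of the substrate charged)

| time / min | product / % |
|---|---|
| 15.0 | 3 |
| 30.0 | 5 |
| 40.0 | 10 |
| 60.0 | 15 |
| 80.0 | 15 |

(each reading ± 1.5 percentage points)

- the best flask by amount of product, in percent of the substrate charged; "all alike" if 1.5 percentage points covers them all (south-west / west / north / all alike)
- amount of product at the end, in percent of the substrate charged, south-west
- amount of product at the end, in percent of the substrate charged, west
- amount of product at the end, in percent of the substrate charged, north

- what was read earlier has a scatter of 1.5 percentage points, one standard deviation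
- at the start none of the gas is in solution

Larch gives 0.0650 h⁻¹ of the charge over 4.00 h, lag included, and maple gives 0.150 h⁻¹ over 60.0 min. Divide them to get 2.31, the factor by which the mean slope grows from larch's 80 °C to maple's 102 °C: the heat gain. Spread it geometrically over the temperature.

Now test each number before trusting it. Take the lag first: larch reads 0 % at 0.500 h, and a lag that long, if misjudged, shifts a flask on larch's slope by 3.2 percentage points. Next take the gain: one scatter on maple's reading moves the south-west slope by 4.55 % of itself. The charge can't be weighed, since from larch to maple it changed together with the temperature, so the gain carries both. Last comes the ceiling: maple reads 15 % at 60.0 min and 15 % at 80.0 min, and north needs such a plateau, since its slope would reach 61.0 %, more than that reading.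

Commit to my own numbers: south-west 28.5 %, west 13.3 %, and north at 15 %, which assumes that maple's plateau carries over to north.

The forecast also picks south-west, with 19 % (13 % to 27 %), west 12 % (7 % to 18 %) and north 7 % (3 % to 15 %), on the ground that “Deactivation appears much steeper in temperature”. Its south-west stands below my 28.5 %, and its north below my 15 %.

South-west gives 33.6 %, west 7.13 %, north 13.7 %, so south-west leads.

    partner + intermediate ⇌ product (K = 580 L mol⁻¹, k = 4.96 L mol⁻¹ min⁻¹, Ea = 61.0 kJ mol⁻¹, ΔH = −90.0 kJ mol⁻¹)
    substrate → intermediate (k = 0.0272 min⁻¹, Ea = 111 kJ mol⁻¹)
    gas ⇌ partner, rate k3*(csat - [partner]) (kL = 0.209 min⁻¹)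
    (constants at 90 °C)

North sits on its ceiling, a case of thermodynamic control: product stands at 13.7 % after 3.00 h and 13.7 % after 30.0 h. Use the heat gain once more. South-west's result is above the 28.5 % it gave. For the west flask run at 95 °C, the gain gives 34.5 %, and that flask holds 31.0 %.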